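- Set the two earlier runs side by side in mM, not in percent. By 50.0 h the larch run lost 13.4 mM of solid substrate and the cedar run 13.4 mM, although cedar charged more.
- Carry the larch loss per hour, 0.268 mM h⁻¹, as the dissolution flux: a zero-order supply, as read from these runs.

| flask | solid substrate | gas phase | remark | time |
|---|---|---|---|---|
| larch | 28 mM | 7.9 mM (held) | run made earlier |  |
| cedar | 44 mM | 7.9 mM (held) | run made earlier |  |
| flask | 20 mM | 7.9 mM (held) |  | 2.0 d |

- larch (time / h: target / %, solid substrate / %): 4.00: 1.1, 95.8; 6.00: 3.0, 94.3; 8.00: 4.2, 93.0; 15.0: 8.9, 85.4; 20.0: 11.8, 81.7; 30.0: 15.1, 72.7; 50.0: 17.4, 52.2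
- cedar (time / h: target / %, solid substrate / %): 4.00: 0.7, 97.9; 6.00: 1.7, 96.3; 8.00: 2.6, 95.8; 15.0: 5.7, 90.3; 20.0: 7.5, 87.3; 30.0: 10.4, 80.2; 50.0: 11.3, 69.5

(readings scatter by 0.5 percentage points)

- how much target there is at 2.0 d, in percent of the solid substrate charged
- concentration of dissolved gas in solution at 2.0 d, in percent of saturation

- solid, in amounts per volume of the solution: solid substrate
- at the start none of the gas is dissolved
- what may be going on: gas phase <-> dissolved gas; starting material + dissolved gas -> target; 2 dissolved gas -> homo dimer; target -> over-reaction product; solid substrate <-> starting material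
- at the start none of the solid substrate is in solution

- The shortest rung is hours. At 4.00 h the larch run held 0.308 mM of target, less than the 1.18 mM that had left the solid substrate, so a dissolved pool fills first.
- The next rung is tens of hours. From 30.0 h to 50.0 h the larch run gained 0.644 mM of target, far less than the 5.74 mM that left the solid substrate, so target is levelling off.
- The longest rung is the charge itself. You divide the flask's 20 mM by the flux and get 74.7 h, longer than the asked 48 h.
- So I expect 35.8% of the solid substrate left in this flask. The larch target at 50.0 h, taken in mM, is 24.4% of this charge, and that is my estimate. The runs hold no reading of dissolved gas, so I give it no number.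
- The forecast says 24% of target and 70% of saturation, and adds: “Dissolved gas is only weakly determined”.
- The flask gives 25.3% of target and 21.8% of saturation.

    gas phase ⇌ dissolved gas, rate k1*(csat - [dissolved gas]) (kL = 1.50 × 10⁻⁵ s⁻¹)
    starting material + dissolved gas → target (k = 0.0690 M⁻¹ s⁻¹)
    2 dissolved gas → homo dimer (k = 0.00300 M⁻¹ s⁻¹)
    target → over-reaction product (k = 1.30 × 10⁻⁵ s⁻¹)
    solid substrate ⇌ starting material, rate k5*(cs5 - [starting material]) while solid is left; crystals form when [starting material] > cs5 (solubility = 9.50 mM, k = 8.40 × 10⁻⁶ s⁻¹)

- At 2.00 d this flask holds 35.8% of its solid substrate, against 35.8% from the flux. Gas then crosses into solution at 0.333 mM h⁻¹, and the flux equals 80.5% of that crossing. For the same flask read at 30 h, the flux leaves 59.8% of the solid substrate, and that flask holds 59.9%.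

The runs were generated by integration on assumed constants; the scatter is artificial.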